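**Plan**

1. Retrosynthesis: cut the ring-B aryl–CH2 bond of the o-hydroxybenzyl fumarate (and its CH2–O bond), then the depsidone ester C(=O)–O bond, then the diaryl ether C–O bond. This leaves a 2-fluoro-3-formylbenzoate (ring A) and a 4-hydroxy-3-alkoxyphthalide (ring B).
2. Enabling feature: the CH2 carbon sits on the only unsubstituted carbon of ring B, between the free phenol carbon (OH next to the lactone C=O) and the depside-oxygen carbon. An o-hydroxybenzyl ester is the adduct of an o-quinone methide and a carboxylic acid, and the phenol oxygen can hold a boron tether that brings formaldehyde to exactly that carbon.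
3. Forward: the ring-B phthalide (amide-directed ortho-formylation, lactol closure) and ring A (lithiation/carboxylation, SNAr) are joined by SNAr to the diaryl ether; DCC lactonisation then closes the seven-membered depsidone ring.
4. The side chain comes last: phenol, formaldehyde and monoallyl fumarate are joined in one operation through a temporary 1,3,2-benzodioxaborin ring; Pd deallylation follows.
5. Stereochemistry: the lactol carbon is fixed early as a mixed acetal with (S)-1-(2-nitrophenyl)ethanol (epimers separated, the unwanted one re-equilibrated), carried unchanged, and unveiled in the last step by photolysis that breaks only the auxiliary-side C–O bond (retention, R).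

Key step: step 14

Remark: the only stereocentre is the hemiacetal carbon of a 3-hydroxyphthalide, which can epimerise by ring–chain tautomerism once it is free; it is therefore kept as a mixed acetal until the last step, and the target is to be isolated and stored cold, away from base and water.
Remark: which C-3 epimer of acetal 10 is favoured cannot be predicted; the route is written for (S)-alcohol 9 giving (3R)-10, and in the mirror-image case the (R)-alcohol would be used, which leads to the same final product.

Step 1
Reactants: 1 2,4,5-trimethoxybenzoic acid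
Product: 3 N,N-diethyl-2,4,5-trimethoxybenzamide, via acid chloride 2 (not isolated)
Conditions: (COCl)2, cat. DMF, CH2Cl2, 0 °C to rt; then Et2NH (3 equiv), 0 °C
Reagents that add atoms: diethylamine (CCNCC)
Why: Acyl chloride formation followed by amidation installs the tertiary amide that directs the next metalation.

Step 2
Reactants: 3 N,N-diethyl-2,4,5-trimethoxybenzamide
Product: 5 N,N-diethyl-2-formyl-3,4,6-trimethoxybenzamide, via aryllithium 4 (not isolated)
Conditions: s-BuLi, TMEDA, THF, −78 °C; DMF, −78 to 0 °C; aq. NH4Cl
Reagents that add atoms: N,N-dimethylformamide (CN(C)C=O)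
Why: Directed ortho-metalation, in which the amide and the 5-methoxy group cooperate to direct lithiation to the one position between them, followed by formylation with DMF.

Step 3
Reactants: 5 N,N-diethyl-2-formyl-3,4,6-trimethoxybenzamide
Product: 6 N,N-diethyl-2-formyl-3,4,6-trihydroxybenzamide
Conditions: BBr3 (6 equiv), CH2Cl2, −78 °C to rt; cold pH 7 phosphate buffer, under argon
Reagents that add atoms: none
Why: Lewis-acid demethylation of the three aryl methyl ethers, with a buffered cold quench intended to return the tertiary amide and the aldehyde unchanged.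

Step 4
Reactants: 6 N,N-diethyl-2-formyl-3,4,6-trihydroxybenzamide
Product: 7 4,6-bis(allyloxy)-N,N-diethyl-2-formyl-3-hydroxybenzamide
Conditions: NaH (3.3 equiv), DMSO, rt; allyl bromide (2.05 equiv), rt; pH 4 work-up
Reagents that add atoms: allyl bromide (C=CCBr)
Why: Regioselective Williamson alkylation of a polyphenoxide, in which the phenoxide ortho to the formyl group is delocalised into the carbonyl and least nucleophilic, as in the selective 3-O-alkylation of 2,3-dihydroxybenzaldehyde dianions, while the twisted tertiary amide does not shield its neighbouring oxygen.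

Step 5
Reactants: 7 4,6-bis(allyloxy)-N,N-diethyl-2-formyl-3-hydroxybenzamide
Product: 8 rac-5,7-bis(allyloxy)-3,4-dihydroxy-2-benzofuran-1(3H)-one
Conditions: TsOH·H2O (1.5 equiv), 1,4-dioxane–H2O 4:1, 90 °C
Reagents that add atoms: water (O)
Why: Acid-mediated neighbouring-group hydrolysis of an ortho-formyl tertiary benzamide, in which the aldehyde hydrate attacks the protonated amide and expels diethylamine to give the 3-hydroxyphthalide, the allyl ethers being acid-stable.

Step 6
Reactants: 8 rac-5,7-bis(allyloxy)-3,4-dihydroxy-2-benzofuran-1(3H)-one; 9 (S)-1-(2-nitrophenyl)ethanol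
Product: 10 (3R)-5,7-bis(allyloxy)-4-hydroxy-3-[(1S)-1-(2-nitrophenyl)ethoxy]-2-benzofuran-1(3H)-one
Conditions: 9 (1.5 equiv), CSA (10 mol%), toluene, 80 °C, 4 Å MS; separation of the C-3 epimers, the unwanted one resubjected
Reagents that add atoms: none
Why: Acid-catalysed pseudo-ester (mixed acetal) formation of a 3-hydroxyphthalide under thermodynamic control, in which the two C-3 epimers are diastereomers that are separated and interconverted under the same conditions, so that C-3 is set as R by the (S)-alcohol.

Step 7
Reactants: 11 2,6-difluoro-4-methylbenzaldehyde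
Product: 14 allyl 2,4-difluoro-3-formyl-6-methylbenzoate, via α-amino alkoxide 12 (not isolated), via aryllithium 13 (not isolated)
Conditions: LiN(Me)CH2CH2NMe2 (from the diamine and n-BuLi), THF, −78 °C; s-BuLi, −78 °C; ClCO2allyl (2.5 equiv), −78 °C; 1 M HCl, 0 °C
Reagents that add atoms: allyl chloroformate (C=CCOC(=O)Cl)
Why: Comins in situ protection of the aldehyde as an α-amino alkoxide, fluorine-directed ortho-lithiation at the only type of ring C–H, and acylation of the aryllithium by the chloroformate, the aldehyde returning on acidic work-up.

Step 8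
Reactants: 14 allyl 2,4-difluoro-3-formyl-6-methylbenzoate; 15 allyl alcohol
Product: 16 allyl 4-(allyloxy)-2-fluoro-3-formyl-6-methylbenzoate
Conditions: K2CO3 (1.5 equiv), 15 (1.2 equiv), DMF, 0 °C to rt
Reagents that add atoms: none
Why: SNAr in which the 4-fluorine (ortho to CHO, para to the ester, open on one side) should be displaced in preference to the 2-fluorine that is buttressed between CHO and ester, transesterification being degenerate.

Step 9
Reactants: 10 (3R)-5,7-bis(allyloxy)-4-hydroxy-3-[(1S)-1-(2-nitrophenyl)ethoxy]-2-benzofuran-1(3H)-one; 16 allyl 4-(allyloxy)-2-fluoro-3-formyl-6-methylbenzoate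
Product: 17 allyl 4-(allyloxy)-2-{[(3R)-5,7-bis(allyloxy)-3-[(1S)-1-(2-nitrophenyl)ethoxy]-1-oxo-1,3-dihydro-2-benzofuran-4-yl]oxy}-3-formyl-6-methylbenzoate
Conditions: Cs2CO3 (1.5 equiv), DMF, 50 °C
Reagents that add atoms: none
Why: SNAr diaryl ether synthesis in which the remaining fluorine is activated by the ortho-formyl and ortho-ester groups and 10 offers a single free phenol, the carbonate base leaving the acetal stereocentre untouched.

Step 10
Reactants: 17 the tetra-allyl diaryl ether
Product: 18 2-{[(3R)-5,7-dihydroxy-3-[(1S)-1-(2-nitrophenyl)ethoxy]-1-oxo-1,3-dihydro-2-benzofuran-4-yl]oxy}-3-formyl-4-hydroxy-6-methylbenzoic acid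
Conditions: Pd(PPh3)4 (10 mol%), sodium p-toluenesulfinate (6 equiv), AcOH (6 equiv), THF, rt
Reagents that add atoms: none
Why: Tsuji–Trost-type deallylation with a sulfinate as allyl acceptor removes the allyl ester and the three aryl allyl ethers under near-neutral conditions that aldehyde, acetal and nitro group tolerate.

Step 11
Reactants: 18 the seco acid
Product: 19 depsidone with free ring-A and ring-B phenols, (R)-lactol carbon as its (S)-1-(2-nitrophenyl)ethyl acetal, ring-B CH unsubstituted
Conditions: DCC (1.2 equiv), THF (high dilution), 0 °C to rt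
Reagents that add atoms: none
Why: Carbodiimide lactonisation as in classical depsidone syntheses, in which only the phenol ortho to the ether-bearing carbon can reach the activated acid and closes the seven-membered dibenzo[b,e][1,4]dioxepin-11-one ring.

Step 12
Reactants: 19 the depsidone diphenol
Product: 20 ring-A allyl ether of 19 (ring-B phenol free)
Conditions: allyl bromide (1.05 equiv), KHCO3 (1.1 equiv), DMF, rt
Reagents that add atoms: allyl bromide (C=CCBr)
Why: Chemoselective Williamson etherification, in which the ring-A phenol (ortho to CHO, para to the depsidone carbonyl) is the markedly more acidic one, so that bicarbonate should generate and allylate only that phenoxide.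

Step 13
Reactants: 21 maleic anhydride; 15 allyl alcohol
Product: 23 monoallyl fumarate, via monoallyl maleate 22 (not isolated)
Conditions: neat, 60 °C; then AcCl (5 mol%), toluene, 80 °C; crystallisation
Reagents that add atoms: none
Why: Alcoholysis of the anhydride gives the maleate half-ester, and acid chloride-catalysed Z-to-E isomerisation (as in monoalkyl fumarate manufacture) gives the fumarate half-ester.

Step 14
Reactants: 20 ring-A allyl ether depsidone with free ring-B phenol; 24 formaldehyde (as paraformaldehyde); 23 monoallyl fumarate
Product: 27 allyl fumarate ester of the ring-B o-hydroxybenzyl alcohol (fully protected target), via dioxaborin 25 (not isolated), via o-quinone methide 26 (not isolated)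
Conditions: PhB(OH)2 (1.5 equiv), (CH2O)n (5 equiv), EtCO2H (0.3 equiv), toluene, 90 °C, Dean–Stark; then 23 (4 equiv), 100 °C; pH 4 aqueous work-up
Reagents that add atoms: none
Why: Proposed new method: the free ring-B phenol condenses with PhB(OH)2 and formaldehyde to an aryloxy(phenyl)boron hemiformal, which delivers the CH2 unit intramolecularly to the only ortho C–H (the ring-B carbon between the phenol carbon and the depside-oxygen carbon) and gives the temporary 4H-1,3,2-benzodioxaborin 25; this is the Nagata ortho-hydroxymethylation, the closest known reaction type, extended here to acyloxylation in the same flask. The six-membered O–B–O–CH2 ring, which is not in the target, is closed by an ortho-specific C–C bond formation through a six-membered cyclic transition state followed by rearomatisation. Acid 23 then protonates the benzylic B–O–CH2 oxygen, the C–O bond ionises with help from the phenolic oxygen to o-quinone methide 26, and the carboxylate adds 1,4 at the exocyclic CH2 to give the o-hydroxybenzyl fumarate while azeotropic water removal drives the exchange and work-up returns PhB(OH)2; opening of benzodioxaborins to o-quinone methides and addition of carboxylic acids to o-quinone methides are each known. No stereocentre is formed, and the acetal carbon should not be touched under these weakly acidic, anhydrous conditions. Site selectivity rests on the substrate, because ring A has no free phenol so boron can anchor only on ring B, whose single free ortho position is the required one; chemoselectivity rests on polarity, because the electron-poor fumarate C=C is inert to the electrophilic quinone methide while the O–H adds.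

Step 15
Reactants: 27 the allyl ether/allyl ester
Product: 28 (S)-1-(2-nitrophenyl)ethyl acetal of the target (free ring-A phenol, free fumaric half-acid)
Conditions: Pd(PPh3)4 (5 mol%), N-methylaniline (5 equiv), THF, 0 °C to rt, dark; cold dilute acid wash
Reagents that add atoms: none
Why: Pd(0)-catalysed allyl transfer to N-methylaniline cleaves the allyl ester and the activated aryl allyl ether without base or hydride, so the o-hydroxybenzyl ester, the fumarate double bond, the aldehyde and the acetal stereocentre should be left alone.

Step 16
Reactants: 28 the nitrophenylethyl acetal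
Product: 29 target, (R)-lactol
Conditions: hν 365 nm (LED, flow), dry degassed MeCN, 0 °C; cold concentration and crystallisation
Reagents that add atoms: none
Why: Photolysis of the o-nitrobenzylic ether (as for 2-nitrobenzyl glycosides) proceeds by intramolecular hydrogen transfer to the nitro group and collapse of the hemiketal at the auxiliary carbon, so only the auxiliary-side C–O bond breaks and the lactol carbon is revealed with retention as R under neutral, aprotic, cold conditions.

**Compound list**

1 | 2,4,5-trimethoxybenzoic acid | COc1cc(OC)c(OC)cc1C(=O)O | starting material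
2 | 2,4,5-trimethoxybenzoyl chloride | COc1cc(OC)c(OC)cc1C(=O)Cl | intermediate
3 | N,N-diethyl-2,4,5-trimethoxybenzamide | CCN(CC)C(=O)c1cc(OC)c(OC)cc1OC | intermediate
4 | 6-lithio derivative of 3 (lithium between the amide and the 5-methoxy group) | CCN(CC)C(=O)c1c([Li])c(OC)c(OC)cc1OC | intermediate
5 | N,N-diethyl-2-formyl-3,4,6-trimethoxybenzamide | CCN(CC)C(=O)c1c(C=O)c(OC)c(OC)cc1OC | intermediate
6 | N,N-diethyl-2-formyl-3,4,6-trihydroxybenzamide | CCN(CC)C(=O)c1c(C=O)c(O)c(O)cc1O | intermediate
7 | 4,6-bis(allyloxy)-N,N-diethyl-2-formyl-3-hydroxybenzamide | CCN(CC)C(=O)c1c(C=O)c(O)c(OCC=C)cc1OCC=C | intermediate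
8 | rac-5,7-bis(allyloxy)-3,4-dihydroxy-2-benzofuran-1(3H)-one (3-hydroxyphthalide) | C=CCOc1cc(OCC=C)c2c(c1O)C(O)OC2=O | intermediate
9 | (S)-1-(2-nitrophenyl)ethanol | C[C@H](O)c1ccccc1[N+](=O)[O-] | starting material
10 | (3R)-5,7-bis(allyloxy)-4-hydroxy-3-[(1S)-1-(2-nitrophenyl)ethoxy]-2-benzofuran-1(3H)-one | C=CCOc1cc(OCC=C)c2c(c1O)[C@H](O[C@@H](C)c1ccccc1[N+](=O)[O-])OC2=O | intermediate
11 | 2,6-difluoro-4-methylbenzaldehyde | Cc1cc(F)c(C=O)c(F)c1 | starting material
12 | lithium α-amino alkoxide from 11 and lithium N,N,N'-trimethylethylenediamide | Cc1cc(F)c(C(O[Li])N(C)CCN(C)C)c(F)c1 | intermediate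
13 | ring-lithiated 12 (lithium between F and CH3) | Cc1cc(F)c(C(O[Li])N(C)CCN(C)C)c(F)c1[Li] | intermediate
14 | allyl 2,4-difluoro-3-formyl-6-methylbenzoate | Cc1cc(F)c(C=O)c(F)c1C(=O)OCC=C | intermediate
15 | allyl alcohol | C=CCO | starting material
16 | allyl 4-(allyloxy)-2-fluoro-3-formyl-6-methylbenzoate | Cc1cc(OCC=C)c(C=O)c(F)c1C(=O)OCC=C | intermediate
17 | allyl 4-(allyloxy)-2-{[(3R)-5,7-bis(allyloxy)-3-[(1S)-1-(2-nitrophenyl)ethoxy]-1-oxo-1,3-dihydro-2-benzofuran-4-yl]oxy}-3-formyl-6-methylbenzoate | Cc1cc(OCC=C)c(C=O)c(Oc2c(OCC=C)cc(OCC=C)c3c2[C@H](O[C@@H](C)c2ccccc2[N+](=O)[O-])OC3=O)c1C(=O)OCC=C | intermediate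
18 | 2-{[(3R)-5,7-dihydroxy-3-[(1S)-1-(2-nitrophenyl)ethoxy]-1-oxo-1,3-dihydro-2-benzofuran-4-yl]oxy}-3-formyl-4-hydroxy-6-methylbenzoic acid | Cc1cc(O)c(C=O)c(Oc2c(O)cc(O)c3c2[C@H](O[C@@H](C)c2ccccc2[N+](=O)[O-])OC3=O)c1C(=O)O | intermediate
19 | depsidone core without the side chain, ring-A and ring-B phenols free, (R)-lactol carbon as (S)-1-(2-nitrophenyl)ethyl acetal | Cc1cc(O)c(C=O)c2c1C(=O)Oc1cc(O)c3c(c1O2)[C@H](O[C@@H](C)c1ccccc1[N+](=O)[O-])OC3=O | intermediate
20 | ring-A allyl ether of 19 | Cc1cc(OCC=C)c(C=O)c2c1C(=O)Oc1cc(O)c3c(c1O2)[C@H](O[C@@H](C)c1ccccc1[N+](=O)[O-])OC3=O | intermediate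
21 | maleic anhydride | O=C1OC(=O)C=C1 | starting material
22 | monoallyl maleate | C=CCOC(=O)/C=C\C(=O)O | intermediate
23 | monoallyl fumarate | C=CCOC(=O)/C=C/C(=O)O | intermediate
24 | formaldehyde (used as paraformaldehyde) | C=O | starting material
25 | 2-phenyl-4H-1,3,2-benzodioxaborin fused to ring B of 20 (O–B(Ph)–O–CH2 bridging the phenol oxygen and the ortho carbon) | Cc1cc(OCC=C)c(C=O)c2c1C(=O)Oc1c3COB(c4ccccc4)Oc3c3c(c1O2)[C@H](O[C@@H](C)c1ccccc1[N+](=O)[O-])OC3=O | intermediate
26 | ring-B o-quinone methide of 20 (exocyclic CH2 on the ortho carbon, phenol carbon as C=O) | Cc1cc(OCC=C)c(C=O)c2c1C(=O)OC1=C(O2)C3=C(C(=O)C1=C)C(=O)O[C@H]3O[C@@H](C)c1ccccc1[N+](=O)[O-] | intermediate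
27 | allyl (E)-butenedioate ester of the ring-B o-hydroxybenzyl alcohol derived from 20 (ring-A allyl ether, nitrophenylethyl acetal) | Cc1cc(OCC=C)c(C=O)c2c1C(=O)Oc1c(COC(=O)/C=C/C(=O)OCC=C)c(O)c3c(c1O2)[C@H](O[C@@H](C)c1ccccc1[N+](=O)[O-])OC3=O | intermediate
28 | (S)-1-(2-nitrophenyl)ethyl acetal of the target at the (R)-lactol carbon | Cc1cc(O)c(C=O)c2c1C(=O)Oc1c(COC(=O)/C=C/C(=O)O)c(O)c3c(c1O2)[C@H](O[C@@H](C)c1ccccc1[N+](=O)[O-])OC3=O | intermediate
29 | target, (R)-lactol, (E)-fumaric half-ester | Cc1cc(O)c(C=O)c2c1C(=O)Oc1c(COC(=O)/C=C/C(=O)O)c(O)c3c(c1O2)[C@H](O)OC3=O | target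

**Count**

Total steps: 16. Longest linear sequence: 13 (steps 1–6, 9–12, 14–16, from 2,4,5-trimethoxybenzoic acid).

**Steps most likely to fail**

Step 14 (proposed new method). The chelated, electron-poor ring-B phenol may be hydroxymethylated too slowly, or the quinone methide may oligomerise before the acid captures it. The fallback sets out from 20 and comes back at 27, and forms the same aryl–CH2 bond by cross-coupling. 20 is brominated at the same ring-B carbon (NBS, MeCN, 0 °C; electrophilic bromination ortho to the only free phenol) to give the ring-B aryl bromide F1. Separately, 23 is O-alkylated with tributyl(iodomethyl)stannane (Cs2CO3, DMF, rt) to give tributylstannylmethyl allyl fumarate F2. Stille coupling of F1 with F2 (Pd2(dba)3, tri-2-furylphosphine, CuI, dioxane, 80 °C; transfer of an oxymethyl group from tin) should give 27.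

Step 16. The freed lactol may epimerise by ring–chain tautomerism during irradiation and isolation. The fallback sets out from 28 and comes back at 29, and sets the configuration by crystallisation instead of by retention. 28 is photolysed as in step 16 without regard to configuration, which would give 29 mixed with its enantiomer, the (S)-lactol F3. The mixture is combined with one equivalent of N,N-dimethyl-1-phenylethylamine (the amine enantiomer and solvent to be chosen by screening). Because the lactol carbon equilibrates in solution through the open formyl-acid form, slow crystallisation should funnel the material into the less soluble diastereomeric salt, the ammonium salt of 29 F4 (crystallisation-induced diastereomer transformation). Cold dilute H3PO4/EtOAc then liberates 29.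

Step 9. Substitution at a C–F carbon flanked by two carbonyl groups by a phenoxide flanked by two substituents may be too slow, with base-mediated degradation competing. The fallback sets out from 10 and 16 and comes back at 20, replacing steps 9–12 by ester formation first and an intramolecular ring closure. 10 is deallylated (Pd(PPh3)4, sodium p-toluenesulfinate, AcOH, THF) to the trihydroxy acetal F5. The allyl ester of 16 is cleaved selectively (Pd(PPh3)4, N-methylaniline 1 equiv, 0 °C; the carboxylate should leave faster than the aryl ether) to 4-(allyloxy)-2-fluoro-3-formyl-6-methylbenzoic acid F6. F6 is esterified with F5 at the most acidic and least hindered 5-OH, para to the lactone carbonyl (DCC, cat. DMAP, CH2Cl2, −20 °C), to give the depside F7. Cs2CO3 in DMF at rt then closes the seven-membered ring by intramolecular SNAr of the 4-phenoxide on the C–F carbon and gives 20 directly, with the ring-A allyl ether still in place. Acyl migration between the 4- and 5-oxygens before ring closure is the point to watch.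

Further compounds
F1 | step 14 | ring-B aryl bromide of 20 (Br on the carbon between the phenol carbon and the depside-oxygen carbon) | Cc1cc(OCC=C)c(C=O)c2c1C(=O)Oc1c(Br)c(O)c3c(c1O2)[C@H](O[C@@H](C)c1ccccc1[N+](=O)[O-])OC3=O
F2 | step 14 | allyl (tributylstannyl)methyl (E)-butenedioate | CCCC[Sn](CCCC)(CCCC)COC(=O)/C=C/C(=O)OCC=C
F3 | step 16 | enantiomer of 29, (S)-lactol | Cc1cc(O)c(C=O)c2c1C(=O)Oc1c(COC(=O)/C=C/C(=O)O)c(O)c3c(c1O2)[C@@H](O)OC3=O
F4 | step 16 | N,N-dimethyl-1-phenylethylammonium salt of 29 (one amine enantiomer, whose configuration the SMILES omits) | CC([NH+](C)C)c1ccccc1.Cc1cc(O)c(C=O)c2c1C(=O)Oc1c(COC(=O)/C=C/C(=O)[O-])c(O)c3c(c1O2)[C@H](O)OC3=O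
F5 | step 9 | (3R)-4,5,7-trihydroxy-3-[(1S)-1-(2-nitrophenyl)ethoxy]-2-benzofuran-1(3H)-one | Oc1cc(O)c2c(c1O)[C@H](O[C@@H](C)c1ccccc1[N+](=O)[O-])OC2=O
F6 | step 9 | 4-(allyloxy)-2-fluoro-3-formyl-6-methylbenzoic acid | Cc1cc(OCC=C)c(C=O)c(F)c1C(=O)O
F7 | step 9 | depside: 5-O-aroyl ester of F5 with F6 | Cc1cc(OCC=C)c(C=O)c(F)c1C(=O)Oc1cc(O)c2c(c1O)[C@H](O[C@@H](C)c1ccccc1[N+](=O)[O-])OC2=O
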